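Take the electrophile used at the plateau, subtract the mean of the nucleophile charged and the target standing there, and nearly the same remainder comes out of both earlier flasks. At 2.50 h it is 20.4% in the east flask and 19.8% in the north-east flask, with readings scattered by 0.3 percentage points.

| setting | east | north-east | flask |
|---|---|---|---|
| electrophile | 20 mM | 20 mM | 20 mM |
| nucleophile | 0.47 equiv | 0.71 equiv | 0.950 equiv |
| buffer base | 3 equiv | 3 equiv | 3.00 equiv |
| buffer acid | 0.10 equiv | 0.10 equiv | 0.100 equiv |
| protic impurity | 4 mM | 4 mM | 4.00 mM |
| remark | run made earlier | run made earlier |  |
| time |  |  | 2.5 h |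

- east (time / h: electrophile / %, target / %): 0.133: 74.0, 13.4; 0.417: 54.7, 23.5; 0.667: 47.8, 26.5; 1.00: 44.4, 28.6; 1.50: 42.6, 28.6; 2.00: 42.1, 29.0; 2.50: 41.7, 28.9
- north-east (time / h: electrophile / %, target / %): 0.200: 58.8, 23.2; 0.333: 48.1, 28.2; 0.500: 40.9, 31.3; 0.667: 36.8, 32.3; 1.00: 32.1, 33.9; 1.50: 28.8, 33.2; 2.50: 27.8, 33.9

(standard deviation of a reading: 0.3 percentage points)

1. part of the electrophile that has reacted at 2.5 h
2. pH of the solution at 2.5 h

- the earlier runs do not show the pH; that part of a forecast is a guess

Here is the count behind that remainder, which is my own view. I suppose that by the plateau each nucleophile has reacted, either with an electrophile or with a target already made. Such a hit spends a second nucleophile on an electrophile that then no longer stands in the target column. Eliminating the hits leaves a mass balance: electrophile used equals the mean of nucleophile and target, plus a remainder. Zero on this scale is the symmetric flask, where electrophile goes no other way. I call the remainder the toll, the electrophile lost outside the nucleophile count, and read it as 20.1%. The ratio c(protic impurity)/c(electrophile) is 20.0%, so I suppose the impurity takes electrophile one for one.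

For the flask, the count needs a target value, and I hold the north-east reading of 33.9%. That gives 84.5% reacted. I have no reckoning for the pH.

The forecast disagrees: “the active nucleophile dies by a first-order side process while it attacks the electrophile”. It gives 82% reacted and a guessed pH of 7.5.

The flask gives 82.8% reacted and pH 6.40, so the forecast lies nearer than my number on conversion.

    electrophile + nucleophile ⇌ acid + target + leaving group (K = 1.01 × 10⁻⁴ M, k = 0.0454 M⁻¹ s⁻¹)
    protonated nucleophile ⇌ nucleophile + acid, settled at all times (K = 6.30 × 10⁻⁵ M)
    buffer acid ⇌ buffer base + acid, settled at all times (K = 1.30 × 10⁻⁶ M)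
    electrophile + protic impurity → quenched substrate (k = 0.113 M⁻¹ s⁻¹)
    nucleophile + target → over-reaction product (k = 0.0352 M⁻¹ s⁻¹)

My held target was close to the flask at 1.25 h, when target there stood at 33.8%, but at 2.50 h it stands in the flask at 32.4%. With that value and 1.6% of the nucleophile still free, the toll of this flask is 19.9%. The neighbouring flask with 1.6 mM of protic impurity reaches 74.0%, with target at 37.8% and 0.80% of its nucleophile free. Its toll comes to 7.99%, against an impurity charge of 8.00% of the electrophile.

The runs stem from a simulated flask from invented constants; noise was put on by code.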